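**Retrosynthetic overview** (flavanone numbering O1, C2–C8a)
1. C2–Ph bond last: Pd/PyOX-catalysed asymmetric conjugate arylation of the achiral chromenedione 12 sets the only stereocentre.
2. 12 ⇒ dienaminone 8 + 2,2-diprenylmalonyl dichloride 5 in one pot: a [3+3] double C-acylation (C6–C7, C4a–C8a) builds carbocycle A first, then the C8a enol displaces Me2NH at C2 and closes pyranone ring C.
3. 8 ⇒ 4-methoxypent-3-en-2-one + DMF-DMA (5-OMe fixed from the start, C2 installed, α′-methyl blocked).
4. 5 ⇒ dimethyl malonate + prenyl bromide (quaternary C8 made before any ring exists).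

Assumption: the PyOX–Pd arylation follows the facial sense reported for cyclic enones ((S)-ligand gives the R product), so the (R)-ligand is specified for the (2S) target; the sign is confirmed against natural material by optical rotation/ECD.

**Route**

Step 1
Reactants: 1 dimethyl malonate; 2 1-bromo-3-methylbut-2-ene (prenyl bromide, 2.2 equiv)
Product: 3 dimethyl 2,2-bis(3-methylbut-2-en-1-yl)malonate
Conditions: NaH (2.2 equiv), THF, 0 → 25 °C
Reagents that add atoms: none
Why: Double malonic ester alkylation (SN2 at the primary allylic bromide) installs the future quaternary C8; no stereocentre.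

Step 2
Reactants: 3 dimethyl 2,2-bis(3-methylbut-2-en-1-yl)malonate
Product: 4 2,2-bis(3-methylbut-2-en-1-yl)malonic acid
Conditions: KOH, EtOH/H2O, reflux; then 1 M HCl, 0 °C, to pH 2
Reagents that add atoms: potassium hydroxide, [K+].[OH-]
Why: Ester saponification (BAc2); the gem-dialkylmalonic acid does not decarboxylate at 0–25 °C, and cold dilute acid avoids lactonisation onto the prenyl alkenes.

Step 3
Reactants: 4 2,2-bis(3-methylbut-2-en-1-yl)malonic acid
Product: 5 2,2-bis(3-methylbut-2-en-1-yl)malonyl dichloride
Conditions: 1-chloro-N,N,2-trimethylprop-1-en-1-amine (2.2 equiv), CH2Cl2, 0 → 20 °C; bulb-to-bulb distillation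
Reagents that add atoms: Ghosez's reagent (1-chloro-N,N,2-trimethylprop-1-en-1-amine), CC(C)=C(Cl)N(C)C
Why: Ghosez α-chloroenamine chlorination converts the acid into the acid chloride under neutral conditions without free HCl, so the trisubstituted alkenes are not hydrochlorinated.

Step 4
Reactants: 6 (E)-4-methoxypent-3-en-2-one; 7 N,N-dimethylformamide dimethyl acetal
Product: 8 (1E,4E)-1-(dimethylamino)-5-methoxyhexa-1,4-dien-3-one
Conditions: neat, 90 °C, MeOH distilled off
Reagents that add atoms: none
Why: Amide-acetal condensation at the ketone α′-methyl gives the E-enaminone; it adds C2 as a formyl equivalent carrying a leaving group and removes the only α′-hydrogens, so later deprotonation can occur only at the γ-methyl (C6).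

Step 5
Reactants: 8 (1E,4E)-1-(dimethylamino)-5-methoxyhexa-1,4-dien-3-one; 5 2,2-bis(3-methylbut-2-en-1-yl)malonyl dichloride
Product: 12 5-methoxy-8,8-bis(3-methylbut-2-en-1-yl)-4H-chromene-4,7(8H)-dione, via silyl trienol ether 9 (not isolated), via acyclic keto acid chloride 10 (not isolated), via monocyclic hydroxy enaminone 11 (not isolated)
Conditions: LDA, THF, −78 °C; TMSCl; evaporate, CH2Cl2; 5 (1.0 equiv), TMSOTf (10 mol%), −78 → 20 °C, 0.02 M
Reagents that add atoms: chlorotrimethylsilane, C[Si](C)(C)Cl (silyl group carried by 9 only)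
Why: Proposed new method: γ-deprotonation/O-silylation (as in the preparation of Brassard's and Rawal's dienes) gives trienol ether 9, whose terminal carbon C6 is C-acylated by one COCl of the symmetric dichloride (closest known type: Chan/Langer [3+3] cyclisations of silyl dienol ethers with 1,3-dielectrophiles) to give 10; the second COCl then acylates C4a intramolecularly, because only this closure gives a six-membered ring (O-acylation would need a 4- or 8-membered ring), forming ring A as enol 11; the HCl released protonates the enaminone and the C8a enol OH displaces dimethylamine at C2 by addition–elimination (chromone synthesis from 2-hydroxyaryl enaminones), closing ring C; OMe at C5 and the ring oxygen at C8a are fixed by construction and no stereocentre is formed.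

Step 6
Reactants: 12 5-methoxy-8,8-bis(3-methylbut-2-en-1-yl)-4H-chromene-4,7(8H)-dione; 13 phenylboronic acid (2 equiv)
Product: 14 Griffinone A, (2S)-5-methoxy-8,8-bis(3-methylbut-2-en-1-yl)-2-phenyl-2,3-dihydro-4H-chromene-4,7(8H)-dione
Conditions: Pd(OCOCF3)2 (5 mol%), (R)-t-BuPyOX (6 mol%), NH4PF6 (30 mol%), H2O (5 equiv), ClCH2CH2Cl, 40–60 °C
Reagents that add atoms: none
Why: Pd(II)/PyOX-catalysed asymmetric conjugate addition of an arylboronic acid (Stoltz protocol, precedented for chromone → flavanone): aryl-Pd adds to C2, the only unsubstituted enone β-carbon, with the face dictated by the ligand t-Bu group; base-free protonolysis of the Pd enolate avoids retro-oxa-Michael racemisation, and the prenyl alkenes and the β-methoxy enone (fully substituted β-carbon) are inert.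

**Compound list**
1 | dimethyl malonate | COC(=O)CC(=O)OC | starting material
2 | 1-bromo-3-methylbut-2-ene (prenyl bromide) | CC(C)=CCBr | starting material
3 | dimethyl 2,2-bis(3-methylbut-2-en-1-yl)malonate | COC(=O)C(CC=C(C)C)(CC=C(C)C)C(=O)OC | intermediate
4 | 2,2-bis(3-methylbut-2-en-1-yl)malonic acid | OC(=O)C(CC=C(C)C)(CC=C(C)C)C(=O)O | intermediate
5 | 2,2-bis(3-methylbut-2-en-1-yl)malonyl dichloride | ClC(=O)C(CC=C(C)C)(CC=C(C)C)C(Cl)=O | intermediate
6 | (E)-4-methoxypent-3-en-2-one | CO/C(C)=C/C(C)=O | starting material
7 | N,N-dimethylformamide dimethyl acetal | COC(OC)N(C)C | starting material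
8 | (1E,4E)-1-(dimethylamino)-5-methoxyhexa-1,4-dien-3-one | CO/C(C)=C/C(=O)/C=C/N(C)C | intermediate
9 | (1E)-5-methoxy-N,N-dimethyl-3-(trimethylsilyloxy)hexa-1,3,5-trien-1-amine (C3=C4 geometry not controlled, irrelevant) | COC(=C)C=C(O[Si](C)(C)C)/C=C/N(C)C | intermediate
10 | (8E)-9-(dimethylamino)-5-methoxy-2,2-bis(3-methylbut-2-en-1-yl)-3,7-dioxonona-5,8-dienoyl chloride | CN(C)/C=C/C(=O)C=C(OC)CC(=O)C(CC=C(C)C)(CC=C(C)C)C(Cl)=O | intermediate
11 | 4-[(2E)-3-(dimethylamino)prop-2-enoyl]-5-hydroxy-3-methoxy-6,6-bis(3-methylbut-2-en-1-yl)cyclohexa-2,4-dien-1-one | COC1=CC(=O)C(CC=C(C)C)(CC=C(C)C)C(O)=C1C(=O)/C=C/N(C)C | intermediate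
12 | 5-methoxy-8,8-bis(3-methylbut-2-en-1-yl)-4H-chromene-4,7(8H)-dione | COC1=CC(=O)C(CC=C(C)C)(CC=C(C)C)C2=C1C(=O)C=CO2 | intermediate
13 | phenylboronic acid | OB(O)c1ccccc1 | starting material
14 | Griffinone A, (2S)-5-methoxy-8,8-bis(3-methylbut-2-en-1-yl)-2-phenyl-2,3-dihydro-4H-chromene-4,7(8H)-dione | COC1=CC(=O)C(CC=C(C)C)(CC=C(C)C)C2=C1C(=O)C[C@@H](c1ccccc1)O2 | target

**Step count**
Total steps: 6. Longest linear sequence: 5 (steps 1, 2, 3, 5, 6).

**Steps most likely to fail, with fallbacks**

Step 5 (ring-forming cascade). The hindered dichloride may react slowly, the enamine α-carbon C3 may be acylated, or oligomers may form. The fallback is an anionic Claisen–Dieckmann [3+3] that sets out from 8 and diester 3. The potassium dienolate of 8 (KHMDS, 2.2 equiv, THF, −78 → 50 °C) attacks one ester of 3 through C6 to give the keto ester methyl 9-(dimethylamino)-5-methoxy-2,2-bis(3-methylbut-2-en-1-yl)-3,7-dioxonona-5,8-dienoate F1. Its delocalised anion is nucleophilic at C4a and closes onto the second ester, which brings the route back at 11 (as its enolate); acidification with HCl/MeOH then gives 12. In the dienolate C3 is not nucleophilic and O-acylation by an ester is reversible; this variant also makes steps 2 and 3 unnecessary.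

Step 6 (asymmetric arylation). The ee may be low, conversion of the pyranone may be poor, or aryl-Pd may react with a prenyl alkene. The fallback sets out from 12: a racemic conjugate addition of a phenyl cuprate (PhMgBr, CuBr·SMe2, TMSCl, THF, −78 °C) gives the racemate, and preparative chiral SFC separates 14 from its enantiomer (2R)-5-methoxy-8,8-bis(3-methylbut-2-en-1-yl)-2-phenyl-2,3-dihydro-4H-chromene-4,7(8H)-dione F2. The route comes back at 14.

Step 4 (enaminone formation). Condensation may occur at the γ-methyl instead of the α′-methyl, or MeO/Me2N exchange may occur at C5. The fallback sets out from 6 and uses a directed Claisen formylation: LDA at −78 °C forms the kinetic α′-enolate, and methyl formate gives the hydroxymethylene ketone (1Z,4E)-1-hydroxy-5-methoxyhexa-1,4-dien-3-one F3 as its lithium salt. Condensation with dimethylamine hydrochloride in MeOH brings the route back at 8.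

**Further compounds**
F1 | step 5 | methyl 9-(dimethylamino)-5-methoxy-2,2-bis(3-methylbut-2-en-1-yl)-3,7-dioxonona-5,8-dienoate | CN(C)/C=C/C(=O)C=C(OC)CC(=O)C(CC=C(C)C)(CC=C(C)C)C(=O)OC
F2 | step 6 | (2R)-5-methoxy-8,8-bis(3-methylbut-2-en-1-yl)-2-phenyl-2,3-dihydro-4H-chromene-4,7(8H)-dione | COC1=CC(=O)C(CC=C(C)C)(CC=C(C)C)C2=C1C(=O)C[C@H](c1ccccc1)O2
F3 | step 4 | (1Z,4E)-1-hydroxy-5-methoxyhexa-1,4-dien-3-one | CO/C(C)=C/C(=O)/C=C\O
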